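**Retrosynthetic overview**
- Target ⇒ 5,6-dibromo-1H-indole: the C3–Br bond is made last by electrophilic bromination.
- 5,6-Dibromoindole ⇒ 4,5-dibromo-2,β-dinitrostyrene: N1–C2 is closed by reductive cyclization. The pyrrole ring is the only ring built; the benzene ring is bought.
- Dinitrostyrene ⇒ 4,5-dibromo-2-nitrobenzaldehyde + nitromethane: the C2–C3 bond comes from a nitronate used as a formyl-anion (d1) equivalent attacking the aldehyde carbon. Condensation and ring closure run in one flask.
- Nitroaldehyde ⇒ 3,4-dibromobenzaldehyde by nitration para to the 3-bromine.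

Assumption: the target has no stereocentre and no stereogenic double bond, so there is no enantiomer to select; the SMILES is taken as the full structure.

**Route**

Step 1
Reactants: 1 3,4-dibromobenzaldehyde
Product: 2 4,5-dibromo-2-nitrobenzaldehyde
Conditions: fuming HNO3 (1.2 equiv), conc. H2SO4, 0–5 °C, 1 h; pour on ice; recrystallise (EtOH)
Reagents that add atoms: nitric acid, O[N+](=O)[O-]
Why: Electrophilic aromatic nitration (SEAr) should go to the ring carbon para to the 3-bromine and ortho to the formyl group, as the second nitration of 1,2-dibromobenzene does in giving 1,2-dibromo-4,5-dinitrobenzene, and the aldehyde survives cold mixed acid, with water as the only co-product.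

Step 2
Reactants: 2 4,5-dibromo-2-nitrobenzaldehyde; 3 nitromethane
Product: 6 5,6-dibromo-1H-indole, via nitroaldol 4 (not isolated), via dinitrostyrene 5 (not isolated)
Conditions: MeNO2 (3 equiv), NH4OAc (1 equiv), AcOH, 100 °C, 2 h; evaporate excess MeNO2; then Fe powder (12 equiv), silica gel, AcOH–toluene 1:3, 90 °C, 1 h (same flask)
Reagents that add atoms: none
Why: In a Henry (nitroaldol) condensation the nitronate of 3 acts as a formyl-anion (d1) equivalent and attacks the electron-poor aldehyde carbon of 2, joining the carbons that become C3 and C2 (both of acceptor type), NH4OAc/AcOH dehydrates racemic 4 to the (E)-nitroalkene 5 (the stereocentre of 4 is erased), and Fe/AcOH then reduces both nitro groups so that the new aniline nitrogen condenses with the imine-level side-chain carbon with loss of ammonia (Nenitzescu-type o,β-dinitrostyrene reductive cyclization), aryl bromides being inert to Fe/AcOH.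

Step 3
Reactants: 6 5,6-dibromo-1H-indole
Product: 7 3,5,6-tribromo-1H-indole
Conditions: NBS (1.0 equiv), DMF, 0 °C, 30 min, dark; aq. Na2S2O3/NaHCO3 work-up; store cold
Reagents that add atoms: N-bromosuccinimide, O=C1CCC(=O)N1Br
Why: Electrophilic aromatic bromination occurs at C3, the enamine-like and most nucleophilic indole position, much faster than at C2 or on the dibrominated benzo ring, so one equivalent of NBS gives the 3-bromide selectively.

**Compound list**

1 | 3,4-dibromobenzaldehyde (achiral) | O=Cc1ccc(Br)c(Br)c1 | starting material
2 | 4,5-dibromo-2-nitrobenzaldehyde (achiral) | O=Cc1cc(Br)c(Br)cc1[N+](=O)[O-] | intermediate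
3 | nitromethane | C[N+](=O)[O-] | starting material
4 | nitroaldol: 1-(4,5-dibromo-2-nitrophenyl)-2-nitroethan-1-ol (racemic, not isolated) | OC(C[N+](=O)[O-])c1cc(Br)c(Br)cc1[N+](=O)[O-] | intermediate
5 | dinitrostyrene: (E)-1,2-dibromo-4-nitro-5-(2-nitroethenyl)benzene (not isolated) | [O-][N+](=O)/C=C/c1cc(Br)c(Br)cc1[N+](=O)[O-] | intermediate
6 | 5,6-dibromo-1H-indole (achiral) | Brc1cc2[nH]ccc2cc1Br | intermediate
7 | 3,5,6-tribromo-1H-indole (achiral) | Brc1cc2[nH]cc(Br)c2cc1Br | target

**Totals**
Total step count: 3. Longest linear sequence: 3.

**Steps most likely to fail, with fallbacks**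

Step 2 (highest risk). The o-nitroaldehyde may give tar in the NH4OAc condensation, the nitroalkene may polymerise, and the crude carried into the iron reduction may be dirty. Fallback: setting out from 2, a Wittig reaction with methoxymethylenetriphenylphosphorane, a different formyl-anion equivalent made from (methoxymethyl)triphenylphosphonium chloride and KOtBu in THF at 0 °C, gives the enol ether 1,2-dibromo-4-(2-methoxyethenyl)-5-nitrobenzene F1 as an E/Z mixture. Fe/AcOH at 80 °C then reduces the nitro group, and the acid closes the amino enol ether onto nitrogen with loss of methanol. No nitroalkene is involved, and the route is rejoined at 6.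

Step 1. The nitro group may enter partly ortho to the 4-bromine (meta to the formyl group), and some aldehyde may be oxidised to the acid. Fallback: setting out from 1, the Henry condensation is run first (MeNO2, NH4OAc, AcOH, 100 °C) to give (E)-1,2-dibromo-4-(2-nitroethenyl)benzene F2. The ring is then nitrated (fuming HNO3, H2SO4, −10 to 0 °C). The nitrovinyl group directs ortho/para and the 3-bromine directs para, so both point to the same carbon, and no oxidisable aldehyde is present. This comes back to the route at 5, which is isolated here and given the Fe/AcOH half of step 2.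

Step 3. Over-bromination to the 2,3-dibromide and acid or light sensitivity of the free 3-bromoindole are the risks. Fallback: setting out from 6, N-silylation (NaH, TBSCl, THF, 0 °C) gives 5,6-dibromo-1-(tert-butyldimethylsilyl)-1H-indole F3. Bromination with NBS in THF at −78 °C gives 3,5,6-tribromo-1-(tert-butyldimethylsilyl)-1H-indole F4, where the bulky silyl group shields C2 and stabilises the product for chromatography. TBAF in THF at 0 °C removes the silyl group and rejoins the route at 7.

**Further compounds**

F1 | step 2 | 1,2-dibromo-4-(2-methoxyethenyl)-5-nitrobenzene (E/Z mixture) | COC=Cc1cc(Br)c(Br)cc1[N+](=O)[O-]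
F2 | step 1 | (E)-1,2-dibromo-4-(2-nitroethenyl)benzene | [O-][N+](=O)/C=C/c1ccc(Br)c(Br)c1
F3 | step 3 | 5,6-dibromo-1-(tert-butyldimethylsilyl)-1H-indole | CC(C)(C)[Si](C)(C)n1ccc2cc(Br)c(Br)cc21
F4 | step 3 | 3,5,6-tribromo-1-(tert-butyldimethylsilyl)-1H-indole | CC(C)(C)[Si](C)(C)n1cc(Br)c2cc(Br)c(Br)cc21
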